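**Strategy.** Ring A (numbered C1 propanoyl-bearing carbon, C2 the adjacent C–O carbon, C3 the CMe2 carbon, C4, C5 the chromenylmethyl-bearing carbon, C6) is opened at C1–C2. Read forwards, C1 is the central carbon of a 1,3-diketone and C2 a methyl ester on the quaternary C3, so a single Dieckmann-type Claisen closure of open-chain trioxo ester 15 forms the C1–C2 bond, ring A and its complete enolised triketone pattern; C3 being quaternary, aromatisation cannot follow. Precursor 15 already holds the chromenylmethyl arm on the future C5 and both phenols as MOM ethers, and its propanoyl ketone is unmasked only one step before cyclisation.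

Key step: step 11

Assumption: in step 4 the pyran ring is taken to close mainly onto the phenol oxygen next to the acetyl group (8-acetyl chromene 9); any 6-acetyl isomer would be removed by chromatography at that stage.

The target has no stereocentre. The chain stereocentre of 14 and 15 is racemic, labile and erased in step 11.

**Chain fragment**

Step 1
Reactants: 1 methyl 3-oxopentanoate
Product: 2 methyl 2-(2-ethyl-1,3-dioxolan-2-yl)acetate
Conditions: HOCH2CH2OH (3 equiv), p-TsOH·H2O (cat.), toluene, reflux, Dean–Stark
Reagents that add atoms: ethylene glycol, OCCO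
Why: Acid-catalysed ketalisation of the ketone of a β-keto ester with azeotropic removal of water is routine, leaves the ester untouched and masks the future propanoyl carbonyl through all later base steps.

Step 2
Reactants: 2 methyl 2-(2-ethyl-1,3-dioxolan-2-yl)acetate
Product: 3 2-(2-ethyl-1,3-dioxolan-2-yl)acetic acid
Conditions: LiOH·H2O, THF/H2O, rt; then 1 M HCl to pH 3, 0 °C, immediate extraction
Reagents that add atoms: lithium hydroxide, [Li+].[OH-]
Why: Saponification (base-mediated ester hydrolysis) cannot harm the ketal, and brief cold acidification frees the acid without opening the dioxolane.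

Step 3
Reactants: 3 2-(2-ethyl-1,3-dioxolan-2-yl)acetic acid; 4 methyl 2,2-dimethyl-3-oxobutanoate
Product: 6 methyl 6-(2-ethyl-1,3-dioxolan-2-yl)-2,2-dimethyl-3,5-dioxohexanoate, via acyl imidazole 5 (not isolated)
Conditions: 3, 1,1'-carbonyldiimidazole (1.1 equiv), THF, rt; solution added to 4 (3.2 equiv)/LiN(i-Pr)2 (3.2 equiv), THF, −78 → −30 °C; aq. NH4Cl
Reagents that add atoms: none
Why: Claisen-type C-acylation of a ketone lithium enolate by an acyl imidazole should be clean because 4 can enolise only at its methyl group, the excess enolate absorbs the imidazole N–H and the acidic 1,3-diketone product, and no alkoxide is released that could cleave the non-enolisable β-keto ester.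

**Arene fragment**

Step 4
Reactants: 7 1-(2,4,6-trihydroxyphenyl)ethanone; 8 3-methylbut-2-enal
Product: 9 1-(5,7-dihydroxy-2,2-dimethyl-2H-chromen-8-yl)ethanone
Conditions: 8 (1.1 equiv), pyridine, 120 °C
Reagents that add atoms: none
Why: Pyridine-mediated chromenylation (Knoevenagel-type C-alkylation of the phloroglucinol ring by the enal, dehydration to an ortho-quinone methide and oxa-6π electrocyclisation) is the standard entry to 2,2-dimethylchromenes of acylphloroglucinols, with the enal held near one equivalent to avoid a second annulation.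

Step 5
Reactants: 9 1-(5,7-dihydroxy-2,2-dimethyl-2H-chromen-8-yl)ethanone
Product: 10 8-acetyl-5,7-dihydroxy-2,2-dimethyl-2H-chromene-6-carbaldehyde
Conditions: POCl3 (1.5 equiv), DMF (3 equiv), EtOAc, 0 °C → rt; then H2O, rt
Reagents that add atoms: N,N-dimethylformamide, CN(C)C=O; water, O
Why: Vilsmeier–Haack formylation can only occur at C6, the single free aromatic position, which is activated by two ortho hydroxyls and the para pyran oxygen far more strongly than the styrene-type C3=C4 bond.

Step 6
Reactants: 10 8-acetyl-5,7-dihydroxy-2,2-dimethyl-2H-chromene-6-carbaldehyde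
Product: 11 8-acetyl-5,7-bis(methoxymethoxy)-2,2-dimethyl-2H-chromene-6-carbaldehyde
Conditions: MOMCl (3 equiv), i-Pr2NEt (4 equiv), n-Bu4NI (cat.), CH2Cl2, 0 → 40 °C
Reagents that add atoms: chloromethyl methyl ether, COCCl
Why: Williamson-type O-alkylation of the two acidic, carbonyl-chelated phenols under a non-enolising amine base gives the bis-acetal, which survives every basic step and later blocks hemiketalisation and ortho-quinone methide extrusion.

Step 7
Reactants: 11 8-acetyl-5,7-bis(methoxymethoxy)-2,2-dimethyl-2H-chromene-6-carbaldehyde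
Product: 12 1-[6-(hydroxymethyl)-5,7-bis(methoxymethoxy)-2,2-dimethyl-2H-chromen-8-yl]ethanone
Conditions: NaBH4 (0.5 equiv), EtOH/CH2Cl2 (1:3), −78 → −40 °C; aq. NH4Cl
Reagents that add atoms: none
Why: Chemoselective borohydride reduction should hold because at low temperature NaBH4 reduces the aldehyde much faster than the di-ortho-substituted, twisted aryl methyl ketone.

Step 8
Reactants: 12 1-[6-(hydroxymethyl)-5,7-bis(methoxymethoxy)-2,2-dimethyl-2H-chromen-8-yl]ethanone
Product: 13 1-[6-(bromomethyl)-5,7-bis(methoxymethoxy)-2,2-dimethyl-2H-chromen-8-yl]ethanone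
Conditions: CBr4 (1.2 equiv), PPh3 (1.2 equiv), 2,6-lutidine (0.5 equiv), CH2Cl2, −20 → 0 °C; cold filtration through silica, used at once
Reagents that add atoms: carbon tetrabromide, BrC(Br)(Br)Br
Why: The Appel reaction brominates under neutral conditions by SN2 displacement of the alkoxyphosphonium ion, so MOM ethers, ketone and chromene are untouched, and the labile electron-rich benzylic bromide is carried forward without storage.

**Union, key step and deprotection**

Step 9
Reactants: 13 1-[6-(bromomethyl)-5,7-bis(methoxymethoxy)-2,2-dimethyl-2H-chromen-8-yl]ethanone; 6 methyl 6-(2-ethyl-1,3-dioxolan-2-yl)-2,2-dimethyl-3,5-dioxohexanoate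
Product: 14 methyl 4-{[8-acetyl-5,7-bis(methoxymethoxy)-2,2-dimethyl-2H-chromen-6-yl]methyl}-6-(2-ethyl-1,3-dioxolan-2-yl)-2,2-dimethyl-3,5-dioxohexanoate (racemic at C4)
Conditions: 6 (1.3 equiv), K2CO3 (2 equiv), acetone, 0 °C → rt
Reagents that add atoms: none
Why: C-alkylation (SN2) of a 1,3-diketone enolate by a benzylic bromide should be site-selective because, with the propanoyl carbonyl masked, C4 is the only doubly activated carbon of 6 and K2CO3 is too weak to enolise the aryl methyl ketone or any singly activated position.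

Step 10
Reactants: 14 methyl 4-{[8-acetyl-5,7-bis(methoxymethoxy)-2,2-dimethyl-2H-chromen-6-yl]methyl}-6-(2-ethyl-1,3-dioxolan-2-yl)-2,2-dimethyl-3,5-dioxohexanoate
Product: 15 methyl 4-{[8-acetyl-5,7-bis(methoxymethoxy)-2,2-dimethyl-2H-chromen-6-yl]methyl}-2,2-dimethyl-3,5,7-trioxononanoate (racemic, enolisable at C4)
Conditions: p-TsOH·H2O (10 mol %), acetone/H2O (10:1), 0 °C → rt, monitored; NaHCO3 quench
Reagents that add atoms: water, O
Why: Acid-catalysed ketal hydrolysis should be selective because a ketone-derived dioxolane ionises to a tertiary oxocarbenium ion far more readily than the formaldehyde-derived aryl MOM acetals, and the short, mild exposure limits cyclodehydration of the freed triketone.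

Step 11
Reactants: 15 methyl 4-{[8-acetyl-5,7-bis(methoxymethoxy)-2,2-dimethyl-2H-chromen-6-yl]methyl}-2,2-dimethyl-3,5,7-trioxononanoate
Product: 16 2-{[8-acetyl-5,7-bis(methoxymethoxy)-2,2-dimethyl-2H-chromen-6-yl]methyl}-3,5-dihydroxy-4,4-dimethyl-6-propanoylcyclohexa-2,5-dien-1-one
Conditions: LiN(SiMe3)2 (3.5 equiv), THF, −78 °C → rt; cold 1 M HCl to pH 3
Reagents that add atoms: none
Why: LiN(SiMe3)2 turns 15 into its polyenolate, in which every ketone is held as an enolate and the methyl ester is the only electrophile; the carbon between the propanoyl carbonyl and the chain C5 carbonyl (chain C6, future ring carbon C1) adds to the ester carbonyl (chain C1, future C2), methoxide leaves, and the new tricarbonyl C–H is deprotonated at once, which pulls the equilibrium to the dianion of 16. The closest known reaction type is the Dieckmann (intramolecular Claisen) cyclisation of 3,5,7-triketo esters to acylphloroglucinol-type rings. Ring A closes in the 6-exo-trig mode, helped by the Thorpe–Ingold effect of the CMe2 group, and because C3 is quaternary the ring stays at the filicinic acid oxidation level. No stereocentre is formed, and the labile chain stereocentre becomes an sp2 enol carbon. The step needs C- over O-acylation and closure over fragmentation: no aldol path exists since the ester α-carbon is quaternary, an enol lactone from O-attack would be reversible whereas the C-acylated product is a stabilised dianion, the hindered silylamide cannot add to a carbonyl while the keto group next to CMe2 is enolised, and the MOM ethers prevent phenoxide-triggered loss of the benzylic arm.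

Step 12
Reactants: 16 2-{[8-acetyl-5,7-bis(methoxymethoxy)-2,2-dimethyl-2H-chromen-6-yl]methyl}-3,5-dihydroxy-4,4-dimethyl-6-propanoylcyclohexa-2,5-dien-1-one
Product: 17 2-[(8-acetyl-5,7-dihydroxy-2,2-dimethyl-2H-chromen-6-yl)methyl]-3,5-dihydroxy-4,4-dimethyl-6-propanoylcyclohexa-2,5-dien-1-one (target)
Conditions: 3 M aq. HCl/MeOH (1:4), 40 °C
Reagents that add atoms: none
Why: Acid-catalysed acetal cleavage (transacetalisation to methanol) removes both aryl MOM ethers, while ring A offers no free carbon for formaldehyde capture, no stereocentre is at risk and 2,2-dimethylchromenes tolerate dilute methanolic HCl.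

**Compound list**

1 | methyl 3-oxopentanoate | CCC(=O)CC(=O)OC | starting material
2 | methyl 2-(2-ethyl-1,3-dioxolan-2-yl)acetate | CCC1(CC(=O)OC)OCCO1 | intermediate
3 | 2-(2-ethyl-1,3-dioxolan-2-yl)acetic acid | CCC1(CC(=O)O)OCCO1 | intermediate
4 | methyl 2,2-dimethyl-3-oxobutanoate | COC(=O)C(C)(C)C(C)=O | starting material
5 | 2-(2-ethyl-1,3-dioxolan-2-yl)-1-(1H-imidazol-1-yl)ethan-1-one (acyl imidazole, formed in the flask) | CCC1(CC(=O)n2ccnc2)OCCO1 | intermediate
6 | methyl 6-(2-ethyl-1,3-dioxolan-2-yl)-2,2-dimethyl-3,5-dioxohexanoate | COC(=O)C(C)(C)C(=O)CC(=O)CC1(CC)OCCO1 | intermediate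
7 | 1-(2,4,6-trihydroxyphenyl)ethanone | CC(=O)c1c(O)cc(O)cc1O | starting material
8 | 3-methylbut-2-enal | CC(C)=CC=O | starting material
9 | 1-(5,7-dihydroxy-2,2-dimethyl-2H-chromen-8-yl)ethanone | CC(=O)c1c(O)cc(O)c2c1OC(C)(C)C=C2 | intermediate
10 | 8-acetyl-5,7-dihydroxy-2,2-dimethyl-2H-chromene-6-carbaldehyde | CC(=O)c1c(O)c(C=O)c(O)c2c1OC(C)(C)C=C2 | intermediate
11 | 8-acetyl-5,7-bis(methoxymethoxy)-2,2-dimethyl-2H-chromene-6-carbaldehyde | CC(=O)c1c(OCOC)c(C=O)c(OCOC)c2c1OC(C)(C)C=C2 | intermediate
12 | 1-[6-(hydroxymethyl)-5,7-bis(methoxymethoxy)-2,2-dimethyl-2H-chromen-8-yl]ethanone | CC(=O)c1c(OCOC)c(CO)c(OCOC)c2c1OC(C)(C)C=C2 | intermediate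
13 | 1-[6-(bromomethyl)-5,7-bis(methoxymethoxy)-2,2-dimethyl-2H-chromen-8-yl]ethanone | CC(=O)c1c(OCOC)c(CBr)c(OCOC)c2c1OC(C)(C)C=C2 | intermediate
14 | methyl 4-{[8-acetyl-5,7-bis(methoxymethoxy)-2,2-dimethyl-2H-chromen-6-yl]methyl}-6-(2-ethyl-1,3-dioxolan-2-yl)-2,2-dimethyl-3,5-dioxohexanoate (racemic) | COC(=O)C(C)(C)C(=O)C(Cc1c(OCOC)c2C=CC(C)(C)Oc2c(C(C)=O)c1OCOC)C(=O)CC1(CC)OCCO1 | intermediate
15 | methyl 4-{[8-acetyl-5,7-bis(methoxymethoxy)-2,2-dimethyl-2H-chromen-6-yl]methyl}-2,2-dimethyl-3,5,7-trioxononanoate (racemic, keto form drawn) | CCC(=O)CC(=O)C(Cc1c(OCOC)c2C=CC(C)(C)Oc2c(C(C)=O)c1OCOC)C(=O)C(C)(C)C(=O)OC | intermediate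
16 | 2-{[8-acetyl-5,7-bis(methoxymethoxy)-2,2-dimethyl-2H-chromen-6-yl]methyl}-3,5-dihydroxy-4,4-dimethyl-6-propanoylcyclohexa-2,5-dien-1-one | CCC(=O)C1=C(O)C(C)(C)C(O)=C(Cc2c(OCOC)c3C=CC(C)(C)Oc3c(C(C)=O)c2OCOC)C1=O | intermediate
17 | 2-[(8-acetyl-5,7-dihydroxy-2,2-dimethyl-2H-chromen-6-yl)methyl]-3,5-dihydroxy-4,4-dimethyl-6-propanoylcyclohexa-2,5-dien-1-one | CCC(=O)C1=C(O)C(C)(C)C(O)=C(Cc2c(O)c3c(c(C(C)=O)c2O)OC(C)(C)C=C3)C1=O | target

**Totals.** Total step count: 12. Longest linear sequence: 9 steps (7 to 17, steps 4 to 12); the chain fragment 6 is made in 3 steps and joins at step 9.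

**Steps most likely to fail**

Step 11 (key step). The diketonate carbon may add too slowly to the hindered ester beside the quaternary carbon, so that reversible O-acylation or methoxide-induced fragmentation of the chain competes with ring closure. The fallback gives up closure on the assembled chain and joins a preformed ring A instead. It sets out from bromide 13, which is used to C-benzylate the free ring carbon of 3,5-dihydroxy-4,4-dimethyl-2-propanoylcyclohexa-2,5-dien-1-one F1 with K2CO3 in acetone. F1 is obtained by geminal C-methylation of commercial 1-(2,4,6-trihydroxyphenyl)propan-1-one with iodomethane and NaOMe in methanol. This alkylation gives 16 directly, where the route is rejoined before step 12.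

Step 9. The bromide may ionise and self-condense before it is intercepted, or the diketonate may be alkylated on oxygen. The fallback replaces the substitution by a carbonyl condensation and needs neither step 7 nor step 8. It sets out from aldehyde 11 and diketone 6: Knoevenagel condensation (piperidine/AcOH, toluene, 4 Å molecular sieves) gives methyl 4-{[8-acetyl-5,7-bis(methoxymethoxy)-2,2-dimethyl-2H-chromen-6-yl]methylidene}-6-(2-ethyl-1,3-dioxolan-2-yl)-2,2-dimethyl-3,5-dioxohexanoate F2 (either alkene isomer serves). Its doubly activated C=C bond is then reduced by hydride transfer from the Hantzsch ester (diethyl 2,6-dimethyl-1,4-dihydropyridine-3,5-dicarboxylate), which leaves the chromene alkene and both ketones alone and returns to the route at 14.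

Step 10. The acid may start to remove the MOM ethers before the ketal is gone, or the liberated 1,3,5-triketone may cyclodehydrate to a 4-pyranone. The fallback avoids a separate unmasking. It sets out from 14, which with LiN(i-Pr)2 (3.3 equiv) in THF at −78 → 0 °C is converted into the 1,3-diketone dianion; its terminal carbanion closes onto the ester in the same Dieckmann sense to give 2-{[8-acetyl-5,7-bis(methoxymethoxy)-2,2-dimethyl-2H-chromen-6-yl]methyl}-6-(2-ethyl-1,3-dioxolan-2-yl)-3,5-dihydroxy-4,4-dimethylcyclohexa-2,5-dien-1-one F3. One treatment with aqueous HCl in methanol then removes the ketal and both MOM ethers together, so no open-chain triketone ever meets acid, and the route is rejoined at 17.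

Further compounds
F1 | step 11 | 3,5-dihydroxy-4,4-dimethyl-2-propanoylcyclohexa-2,5-dien-1-one | CCC(=O)C1=C(O)C(C)(C)C(O)=CC1=O
F2 | step 9 | methyl 4-{[8-acetyl-5,7-bis(methoxymethoxy)-2,2-dimethyl-2H-chromen-6-yl]methylidene}-6-(2-ethyl-1,3-dioxolan-2-yl)-2,2-dimethyl-3,5-dioxohexanoate (alkene geometry not fixed) | COC(=O)C(C)(C)C(=O)C(=Cc1c(OCOC)c2C=CC(C)(C)Oc2c(C(C)=O)c1OCOC)C(=O)CC1(CC)OCCO1
F3 | step 10 | 2-{[8-acetyl-5,7-bis(methoxymethoxy)-2,2-dimethyl-2H-chromen-6-yl]methyl}-6-(2-ethyl-1,3-dioxolan-2-yl)-3,5-dihydroxy-4,4-dimethylcyclohexa-2,5-dien-1-one | CCC1(OCCO1)C1=C(O)C(C)(C)C(O)=C(Cc2c(OCOC)c3C=CC(C)(C)Oc3c(C(C)=O)c2OCOC)C1=O
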